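The molecule is divided at the methylene bridge into a butyryl chromene made from phloroglucinol and the dearomatised acetyl ring B. The quaternary C6 of ring B (methyl, geranyl) is the only stereocentre. The strategy rests on the C1–C6 bond of ring B. With O3 and O5 methylated, ring B is a cyclohexa-2,4-dienone whose carbonyl carbon C1 carries C6 as its α-substituent, and photochemical α-cleavage of this bond is the characteristic reaction of that chromophore. Light converts the racemic dimethoxy dienone into an achiral dienylketene. A chiral isothiourea recloses it, so one operation rebuilds C1–C6, ring B and the C6 configuration from the whole racemate.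

Key step: step 5

**Remarks before the steps**
- **Ring-B numbering:** C1 is the dienone carbonyl, C2 the C–H carbon that later carries the bridge, C3 bears O3, C4 bears the acetyl group, C5 bears O5, and C6 is the quaternary carbon.
- **Structure check:** the constitution and configuration of the racemic and the enantiopure dienone match ring B of the target and need no correction. Only the descriptor changes. C6 is S in the dienone, where C1=O outranks C5. The same centre is R in the free triketone and in the target, where the acetyl-side enol carbon outranks the bridge-side one.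
- **Ketene geometry:** the ketene is not one species, because C5=C6 can be E or Z. Both isomers are achiral, but a closure governed only by the helical sense of the chain would turn them into opposite enantiomers. The catalyst must therefore tell methyl from CH2 at C6, so a Lewis base is chosen that sits on C1, the atom that bonds to C6.
- **Installing the locks:** diazoalkane methylation of free acyl triketones of this type goes to the oxygen beside the quaternary carbon and remote from the acyl group (O1). That would lock the wrong tautomer. The O3 methyl is therefore placed on the arene before dearomatisation, which leaves a single enolic OH (O5–H) for the second methylation.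
- **Chromene regiochemistry:** with three free hydroxyls the non-chelated para oxygen would compete in the pyran closure and give the 6-acyl chromene. It is blocked as a silyl ether.
- **Light sensitivity:** the enantiopure dienone is configurationally stable only in the dark and is handled under yellow light.
- **Catalyst choice:** the sense of induction of the new closure cannot be derived from precedent. Both antipodes of HyperBTM are available, and the route is written for the one that is found to enrich the (S)-dienone.

**Route**

Step 1
Reactants: 1 2-methylphloroglucinol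
Product: 2 5-methoxy-2-methylbenzene-1,3-diol
Conditions: MeOH, dry HCl (sat.), rt, stopped at partial conversion
Reagents that add atoms: methanol, CO
Why: Acid-catalysed etherification of a phloroglucinol through its keto tautomer (the classical alcohol/HCl method) should occur first at the one hydroxyl without an ortho substituent, the one para to the methyl group, and over-methylated material is removed by chromatography.

Step 2
Reactants: 2 5-methoxy-2-methylbenzene-1,3-diol
Product: 3 1-(2,4-dihydroxy-6-methoxy-3-methylphenyl)ethan-1-one
Conditions: Ac2O (1.05 equiv), BF3·OEt2 (solvent), 0 → 50 °C; aq. NaOAc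
Reagents that add atoms: acetic anhydride, CC(=O)OC(C)=O
Why: Friedel–Crafts C-acetylation (O-acylation/Fries under BF3) can give only one ketone because the two free ring carbons of 2 are equivalent, and the chelated, deactivated product resists a second acylation.

Step 3
Reactants: 3 1-(2,4-dihydroxy-6-methoxy-3-methylphenyl)ethan-1-one; 4 geranyl bromide
Product: 5 rac-4-acetyl-6-geranyl-5-hydroxy-3-methoxy-6-methylcyclohexa-2,4-dien-1-one
Conditions: LiHMDS (2.1 equiv), THF, −78 → 0 °C; 4 (1.0 equiv), 0 °C → rt; 1 M HCl
Reagents that add atoms: none
Why: In this alkylative dearomatisation, doubly deprotonated 3 is C-alkylated by the allylic bromide (SN2, E-alkene kept) at the methyl-bearing carbon between the two oxido groups, which creates C6 without stereocontrol as a racemate, and the isomer alkylated at the ring C–H carbon stays aromatic and is separated by chromatography.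

Step 4
Reactants: 5 rac-4-acetyl-6-geranyl-5-hydroxy-3-methoxy-6-methylcyclohexa-2,4-dien-1-one
Product: 6 rac-4-acetyl-6-geranyl-3,5-dimethoxy-6-methylcyclohexa-2,4-dien-1-one
Conditions: TMSCHN2 (1.5 equiv), toluene/MeOH 4:1, 0 °C
Reagents that add atoms: (trimethylsilyl)diazomethane, C[Si](C)(C)C=[N+]=[N-]
Why: In this diazoalkane O-methylation of an acidic enol, the only acidic proton of 5 sits on O5 in the chelate with the acetyl group and methyl transfer follows proton transfer inside the ion pair, so O5 and not the remote O1 should be methylated, which locks the ketone at C1 next to C6.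

Step 5
Reactants: 6 rac-4-acetyl-6-geranyl-3,5-dimethoxy-6-methylcyclohexa-2,4-dien-1-one
Product: 9 (S)-4-acetyl-6-geranyl-3,5-dimethoxy-6-methylcyclohexa-2,4-dien-1-one, via dienylketene 7 (not isolated), via isothiouronium trienolate 8 (not isolated)
Conditions: hν (365 nm LED), HyperBTM (20 mol%, as whichever enantiomer delivers 9), toluene (5 mM), 4 Å MS, Ar, −78 °C, to the photostationary state; light off, −78 → −20 °C; work-up under yellow light
Reagents that add atoms: none
Why: Proposed new method: excitation of either enantiomer of 6 breaks the C1–C6 bond (photochemical α-cleavage, formally a 6π ring opening) and gives dienylketene 7, in which C6 is a trigonal alkene carbon, so both enantiomers drain into one achiral pool (E and Z about C5=C6, which exchange through 6 while the light is on). HyperBTM adds reversibly to the ketene carbon C1 and gives isothiouronium trienolate 8, in which C6, the far end of the trienolate, bonds to the activated acyl carbon C1 with loss of the catalyst, which re-forms C1–C6 and closes six-membered ring B in a 6-(enolendo)-exo-trig mode. The closest known reaction types are the Barton–Quinkert opening of cyclohexa-2,4-dienones with thermal reclosure, catalytic photochemical deracemisation, and Lewis-base-catalysed enantioselective C-acylation (Steglich-type acyl transfer) that builds quaternary carbons; their union on a dienylketene has not been shown. The new C6 stereocentre is controlled by the catalyst alone: the 1,5-S···O contact keeps the acyl unit coplanar with the isothiouronium ring, the phenyl and isopropyl groups screen one face, and the closure that turns the small C6 methyl instead of the geranyl CH2 toward the catalyst should be favoured, which is expected to select the same face of C6 from both ketene isomers. As 9 is as photoactive as 6, material keeps cycling until a photostationary state is reached whose enantiomer ratio is fixed by this face selectivity and by the share of the uncatalysed, racemic disrotatory 6π closure, which −78 °C and the catalyst loading are meant to keep small. The step also needs freedom from irreversible ketene capture, which the substrate secures through the O3 and O5 methyl ethers (no OH that could add or tautomerise) and through the Z C3=C4 bond inherited from the ring, which holds the acetyl oxygen away from C1, while a dry, aprotic, dilute medium and a catalyst transparent at 365 nm do the rest.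

Step 6
Reactants: 9 (S)-4-acetyl-6-geranyl-3,5-dimethoxy-6-methylcyclohexa-2,4-dien-1-one
Product: 10 (R)-2-acetyl-4-geranyl-3,5-dihydroxy-4-methylcyclohexa-2,5-dien-1-one
Conditions: LiOH·H2O (10 equiv), 1,4-dioxane/H2O 3:1, dark, rt → 80 °C; 1 M HCl to pH 3, 0 °C
Reagents that add atoms: lithium hydroxide, [Li+].[OH-]
Why: Hydroxide saponifies the two vinylogous methyl esters by addition–elimination, first at unhindered C3 and then at C5 next to C6, under conditions that prenylated acylphloroglucinol methyl enol ethers tolerate, and the all-carbon quaternary centre has no enolisation path, so the configuration is kept and only the descriptor changes from S to R.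

Step 7
Reactants: 11 phloroglucinol
Product: 12 1-(2,4,6-trihydroxyphenyl)butan-1-one
Conditions: butyric acid (1.1 equiv), BF3·OEt2 (solvent), 80 °C; aq. NaOAc
Reagents that add atoms: butyric acid, CCCC(=O)O
Why: In this Friedel–Crafts (Nencki-type) C-acylation of symmetrical phloroglucinol all three ring carbons are equivalent, and the chelated monoketone is deactivated toward a second acylation.

Step 8
Reactants: 12 1-(2,4,6-trihydroxyphenyl)butan-1-one
Product: 13 1-[4-(tert-butyldimethylsilyloxy)-2,6-dihydroxyphenyl]butan-1-one
Conditions: TBSCl (1.0 equiv), imidazole (2 equiv), DMF, 0 °C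
Reagents that add atoms: tert-butyldimethylsilyl chloride, CC(C)(C)[Si](C)(C)Cl
Why: The silylation should be selective because the para hydroxyl is the most acidic and the only one outside the hydrogen-bonded 2,6-dihydroxyaryl ketone motif, and blocking it leaves only the ortho oxygens for the pyran closure.

Step 9
Reactants: 13 1-[4-(tert-butyldimethylsilyloxy)-2,6-dihydroxyphenyl]butan-1-one; 14 3-methylbut-2-enal (prenal)
Product: 16 1-[5-(tert-butyldimethylsilyloxy)-7-hydroxy-2,2-dimethyl-2H-chromen-8-yl]butan-1-one, via o-quinone methide 15 (not isolated)
Conditions: 14 (1.3 equiv), ethylenediammonium diacetate (10 mol%), toluene, 4 Å MS, 100 °C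
Reagents that add atoms: none
Why: Amine-salt-catalysed Knoevenagel-type condensation of the enal at a free ring carbon gives o-quinone methide 15, whose oxa-6π electrocyclisation can use only an oxygen ortho to the butyryl group, so the 8-acyl chromene is the sole regioisomer (the two ortho halves of 13 are equivalent).

Step 10
Reactants: 16 1-[5-(tert-butyldimethylsilyloxy)-7-hydroxy-2,2-dimethyl-2H-chromen-8-yl]butan-1-one
Product: 17 1-(5,7-dihydroxy-2,2-dimethyl-2H-chromen-8-yl)butan-1-one
Conditions: Et3N·3HF, THF, 0 °C → rt
Reagents that add atoms: none
Why: Fluoride cleaves the phenolic silyl ether under nearly neutral conditions that leave the chromene alkene and the aryl ketone untouched.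

Step 11
Reactants: 17 1-(5,7-dihydroxy-2,2-dimethyl-2H-chromen-8-yl)butan-1-one
Product: 18 1-{6-[(dimethylamino)methyl]-5,7-dihydroxy-2,2-dimethyl-2H-chromen-8-yl}butan-1-one
Conditions: CH2(NMe2)2 (1.2 equiv), 1,4-dioxane, rt
Reagents that add atoms: bis(dimethylamino)methane, CN(C)CN(C)C
Why: Mannich aminomethylation with a preformed aminal, activated by the acidic phenol, takes place at C6 of the chromene, the only free and doubly hydroxyl-activated ring carbon, and the absence of free formaldehyde suppresses symmetrical methylene-bis coupling.

Step 12
Reactants: 10 (R)-2-acetyl-4-geranyl-3,5-dihydroxy-4-methylcyclohexa-2,5-dien-1-one; 18 1-{6-[(dimethylamino)methyl]-5,7-dihydroxy-2,2-dimethyl-2H-chromen-8-yl}butan-1-one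
Product: 20 target CNP0152509.1, via o-quinone methide 19 (not isolated)
Conditions: 10 (1.0 equiv), 18 (1.2 equiv), AcOH (2 equiv), 1,4-dioxane, Ar, 70 °C
Reagents that add atoms: none
Why: In this Mannich-base route to unsymmetrical methylene-bridged phloroglucinols, protonation of the benzylic amine and loss of dimethylamine give o-quinone methide 19, Michael addition of the free C–H carbon of vinylogous acid 10 forms the bridge, and the weakly acidic medium avoids base-induced bridge scrambling and does not touch the quaternary stereocentre.

**Compound list**

1 | 2-methylphloroglucinol (2-methylbenzene-1,3,5-triol) | Cc1c(O)cc(O)cc1O | starting material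
2 | 5-methoxy-2-methylbenzene-1,3-diol | COc1cc(O)c(C)c(O)c1 | intermediate
3 | 1-(2,4-dihydroxy-6-methoxy-3-methylphenyl)ethan-1-one | COc1cc(O)c(C)c(O)c1C(C)=O | intermediate
4 | geranyl bromide, (2E)-1-bromo-3,7-dimethylocta-2,6-diene | BrC/C=C(\C)CCC=C(C)C | starting material
5 | rac-4-acetyl-6-[(2E)-3,7-dimethylocta-2,6-dien-1-yl]-5-hydroxy-3-methoxy-6-methylcyclohexa-2,4-dien-1-one | COC1=CC(=O)C(C)(C/C=C(\C)CCC=C(C)C)C(O)=C1C(C)=O | intermediate
6 | rac-4-acetyl-6-geranyl-3,5-dimethoxy-6-methylcyclohexa-2,4-dien-1-one | COC1=CC(=O)C(C)(C/C=C(\C)CCC=C(C)C)C(OC)=C1C(C)=O | intermediate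
7 | dienylketene, (3Z,8E)-4-acetyl-3,5-dimethoxy-6,9,13-trimethyltetradeca-1,3,5,8,12-pentaen-1-one, E and Z about C5=C6 | O=C=C/C(OC)=C(C(C)=O)\C(OC)=C(C)C/C=C(\C)CCC=C(C)C | intermediate
8 | isothiouronium trienolate, adduct of HyperBTM through its imine nitrogen to C1 of 7 (the SMILES omits the configuration of the catalyst) | CC(C)C1CN2c3ccccc3SC2=[N+](C([O-])=C/C(OC)=C(C(C)=O)\C(OC)=C(C)C/C=C(\C)CCC=C(C)C)C1c1ccccc1 | intermediate
9 | (S)-4-acetyl-6-geranyl-3,5-dimethoxy-6-methylcyclohexa-2,4-dien-1-one | COC1=CC(=O)[C@@](C)(C/C=C(\C)CCC=C(C)C)C(OC)=C1C(C)=O | intermediate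
10 | (R)-2-acetyl-4-geranyl-3,5-dihydroxy-4-methylcyclohexa-2,5-dien-1-one | O=C1C=C(O)[C@@](C)(C/C=C(\C)CCC=C(C)C)C(O)=C1C(C)=O | intermediate
11 | phloroglucinol | Oc1cc(O)cc(O)c1 | starting material
12 | 1-(2,4,6-trihydroxyphenyl)butan-1-one | CCCC(=O)c1c(O)cc(O)cc1O | intermediate
13 | 1-[4-(tert-butyldimethylsilyloxy)-2,6-dihydroxyphenyl]butan-1-one | CCCC(=O)c1c(O)cc(O[Si](C)(C)C(C)(C)C)cc1O | intermediate
14 | 3-methylbut-2-enal (prenal) | CC(C)=CC=O | starting material
15 | o-quinone methide, 2-butyryl-5-(tert-butyldimethylsilyloxy)-3-hydroxy-6-(3-methylbut-2-enylidene)cyclohexa-2,4-dien-1-one | CCCC(=O)C1=C(O)C=C(O[Si](C)(C)C(C)(C)C)C(=CC=C(C)C)C1=O | intermediate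
16 | 1-[5-(tert-butyldimethylsilyloxy)-7-hydroxy-2,2-dimethyl-2H-chromen-8-yl]butan-1-one | CCCC(=O)c1c(O)cc(O[Si](C)(C)C(C)(C)C)c2c1OC(C)(C)C=C2 | intermediate
17 | 1-(5,7-dihydroxy-2,2-dimethyl-2H-chromen-8-yl)butan-1-one | CCCC(=O)c1c(O)cc(O)c2c1OC(C)(C)C=C2 | intermediate
18 | 1-{6-[(dimethylamino)methyl]-5,7-dihydroxy-2,2-dimethyl-2H-chromen-8-yl}butan-1-one | CCCC(=O)c1c(O)c(CN(C)C)c(O)c2c1OC(C)(C)C=C2 | intermediate
19 | o-quinone methide, 8-butyryl-7-hydroxy-2,2-dimethyl-6-methylidene-2H-chromen-5(6H)-one | CCCC(=O)C1=C(O)C(=C)C(=O)C2=C1OC(C)(C)C=C2 | intermediate
20 | target: (R)-2-acetyl-6-[(8-butyryl-5,7-dihydroxy-2,2-dimethyl-2H-chromen-6-yl)methyl]-4-geranyl-3,5-dihydroxy-4-methylcyclohexa-2,5-dien-1-one | CCCC(=O)c1c(O)c(CC2=C(O)[C@@](C)(C/C=C(\C)CCC=C(C)C)C(O)=C(C(C)=O)C2=O)c(O)c2c1OC(C)(C)C=C2 | target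

**Totals**
- Total step count: 12.
- Longest linear sequence: 7 steps (steps 1–6, then step 12). The chromene branch has 6 (steps 7–11, then step 12).

**Steps most likely to fail**

1. **Step 5 (new method).**
   - Risk:
     - The ketene may be lost through irreversible channels. These are photochemical or thermal isomerisation of the dienone/ketene pair to a bicyclic ketone, light- or catalyst-induced rotation about C3=C4 followed by lactonisation through the acetyl oxygen, and Lewis-base-induced ketene dimerisation.
     - The racemic thermal closure may outrun the catalysed one.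
     - The two ketene geometrical isomers may close with opposite facial outcome, which would cap the enrichment.
   - Fallback (known chemistry): it sets out from 6 and returns at 9.
     - Racemic 6 is resolved by preparative SFC on an immobilised polysaccharide chiral phase, and the (S)-enantiomer is 9.
     - The unwanted (R)-4-acetyl-6-geranyl-3,5-dimethoxy-6-methylcyclohexa-2,4-dien-1-one F1 is racemised by irradiation in toluene at room temperature without catalyst (photochemical opening, thermal reclosure) and resolved again.

2. **Step 3.**
   - Risk: site selectivity may be poor, with alkylation at the ring C–H carbon or on oxygen competing with attack at the methyl-bearing carbon, and a second alkylation may follow.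
   - Fallback (blocking-group approach): it sets out from 3 and returns at 5.
     - NBS (1 equiv, MeCN, 0 °C) brominates the only free ring carbon and gives 1-(3-bromo-4,6-dihydroxy-2-methoxy-5-methylphenyl)ethan-1-one F2.
     - Deprotonation and alkylation with 4 as in step 3 are now directed to the methyl-bearing carbon. This gives rac-4-acetyl-2-bromo-6-geranyl-5-hydroxy-3-methoxy-6-methylcyclohexa-2,4-dien-1-one F3.
     - Na2SO3 in aqueous MeOH removes the bromine through the keto tautomer, as in the sulfite debromination of polybrominated resorcinols, and gives 5.

3. **Step 4.**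
   - Risk: site selectivity of methyl transfer among O5, the acetyl oxygen and O1 may be poor, so a wrong tautomer would be locked.
   - Fallback (both methyl ethers fixed on the arene): it sets out from 3 and returns at 6.
     - BnBr/K2CO3/acetone benzylates the non-chelated para hydroxyl and gives 1-[4-(benzyloxy)-2-hydroxy-6-methoxy-3-methylphenyl]ethan-1-one F4.
     - MeI/K2CO3/DMF methylates the chelated hydroxyl and gives 1-[4-(benzyloxy)-2,6-dimethoxy-3-methylphenyl]ethan-1-one F5.
     - Hydrogenolysis (H2, Pd/C) gives 1-(4-hydroxy-2,6-dimethoxy-3-methylphenyl)ethan-1-one F6.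
     - The sodium phenolate of F6 (NaH, toluene) is ortho-C-alkylated with 4 in the non-polar medium at the methyl-bearing carbon, which gives 6 with unambiguous methoxy positions.

**Further compounds**

F1 | step 5 | (R)-4-acetyl-6-geranyl-3,5-dimethoxy-6-methylcyclohexa-2,4-dien-1-one | COC1=CC(=O)[C@](C)(C/C=C(\C)CCC=C(C)C)C(OC)=C1C(C)=O
F2 | step 3 | 1-(3-bromo-4,6-dihydroxy-2-methoxy-5-methylphenyl)ethan-1-one | COc1c(Br)c(O)c(C)c(O)c1C(C)=O
F3 | step 3 | rac-4-acetyl-2-bromo-6-geranyl-5-hydroxy-3-methoxy-6-methylcyclohexa-2,4-dien-1-one | COC1=C(Br)C(=O)C(C)(C/C=C(\C)CCC=C(C)C)C(O)=C1C(C)=O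
F4 | step 4 | 1-[4-(benzyloxy)-2-hydroxy-6-methoxy-3-methylphenyl]ethan-1-one | COc1cc(OCc2ccccc2)c(C)c(O)c1C(C)=O
F5 | step 4 | 1-[4-(benzyloxy)-2,6-dimethoxy-3-methylphenyl]ethan-1-one | COc1cc(OCc2ccccc2)c(C)c(OC)c1C(C)=O
F6 | step 4 | 1-(4-hydroxy-2,6-dimethoxy-3-methylphenyl)ethan-1-one | COc1cc(O)c(C)c(OC)c1C(C)=O
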